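## Structural features

The target is a flavonol. A phloroglucinol-type benzene ring A (oxygens on C5 and C7) is fused through C4a–C8a to a 4-pyranone ring C (O1–C2=C3–C4=O), and C2 carries the catechol-type ring B through the C2–C1' bond. There is no stereocentre, so the problem is the differentiation of five oxygens: the enolic O3 and the phenolic O3' carry hydrogen sulfate groups, while O5, O7 and O4' are free. The sulfate monoesters are the fragile groups; they hydrolyse in acid (the enol sulfate on C3 most easily) but, as salts, tolerate mild base and neutral hydrogenolysis. The real difficulty is that O7 and O4', which must end up free, are the most acidic phenols and the most reactive towards sulfating agents. They therefore need masks that come off under neutral conditions, whereas O5 is shielded only by its hydrogen bond to the C4 carbonyl. The key step uses the fact that the O1–C2(aryl)=C3(OH)–C4(=O) array of ring C is, at the oxidation level of a dibromide, an isomer of the O1–C2(=CH–aryl)–C3(=O) array of a 2-benzylidenebenzofuran-3-one. Ring C can thus be made by enlarging a five-membered ring, with hydroxide supplying O3 and with the 3-OH and 3'-OH, the two sulfation sites, emerging free.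

## Logic of the disconnections

11 ⇒ 10. The two benzyl C–O bonds at O7 and O4' are cut last in the retrosynthesis. Sulfate monoesters do not survive acidic deprotection but do survive neutral hydrogenolysis, so benzyl is the only mask needed. The forward step must stay at neutral to slightly basic pH and must not reduce the C2=C3 bond.

10 ⇒ 9. The two S–O bonds at O3 and O3' are cut. This places sulfation one step from the end, so the sensitive groups are carried through a single operation. Compound 9 has exactly three free hydroxyls, and the forward step must leave the chelated 5-OH alone while reacting at both others.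

9 ⇒ 5 (through 6, 7 and 8). The O1–C2 bond of ring C is cut and O1 is reconnected to C3, which contracts the pyranone to a benzofuranone with an exocyclic alkene and removes the 3-oxygen. Ring A and ring B then arrive with all their oxygens in place. A precursor with ring A fully acylated would come out of this step with O7 free, and the later benzylation would then have to distinguish the 7-OH from the enolic 3-OH. The benzyl group is therefore placed on that oxygen before the ring enlargement, so the step delivers 9 with O7 and O4' already masked. The forward step requires bromine to add to the alkene rather than substitute the rings, and the base that drives the rearrangement also removes the two acetyl groups.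

5 ⇒ 4. Two acetyl C–O bonds are cut. The acetates mask the phenols and lower the electron density of both rings for the bromination, and they cost no deprotection step.

4 ⇒ 3. The benzyl C–O bond at O6 of the benzofuranone is cut. In 3 only this phenol is para to the ring carbonyl and strongly acidic, whereas the later flavonol has a competing 3-OH. The forward step requires mono-alkylation of the most acidic phenol only.

3 ⇒ 1 + 2. The exocyclic C=C bond is cut by a retro-aldol condensation. Both pieces are commercial, 1 carries ring A with its two oxygens, and 2 carries ring B with O4' already distinguished from O3'. The forward step must give the (Z)-alkene, which is the thermodynamically preferred isomer.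

## Other disconnections considered

Alternative 1: Ring A itself is cut at C4a–C8a and C5–C6 and rebuilt from 3-(benzyloxy)cyclobut-2-en-1-one A2 and the siloxy diyne A3.
- **Forward step:** Heating A2 opens it to a vinylketene, which adds across the electron-rich siloxyalkyne of A3. The resulting vinylcyclobutenone opens and recloses by a six-electron electrocyclisation to give phenol A1.
- **In favour:** The pericyclic cascade is dependable and its regiochemistry is fixed by the polarisation of the ynol ether. A1 carries the three ring A oxygens in three different forms (free OH, silyl ether, benzyl ether). On this differentiation the alternative is better than the chosen plan, which relies on acidity differences.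
- **Against:** It constructs a ring that is commercially available in 1. A3 is a sensitive, doubly propargylic silyl ether that needs several steps. After A1 the chain must be desilylated, oxidised to the ynone and closed in the 6-endo mode (a 5-exo closure would give a benzofuranone), which gives flavone A4 without the 3-oxygen, so a separate C3 hydroxylation and protecting-group changes follow.
- **Comparison:** Mechanistically the key step is at least as predictable as the ring enlargement. Structurally it solves a problem the target does not pose. In step economy it should need at least twice the six steps of the chosen plan.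

Alternative 2: Ring C is cut at C8a–O1, C4a–C4 and O1–C2, and is assembled from the aryne precursor A6 and the acrylic acid A7.
- **Forward step:** CsF releases the aryne from A6. The carboxylate of A7 adds to the aryne carbon remote from the neighbouring benzyloxy group, the aryl anion attacks the ester carbonyl, and the four-membered intermediate opens to an ortho-acyl phenoxide. This closes onto the enone by oxa-Michael addition to give the trans chromanone A5.
- **In favour:** Three bonds form in one convergent operation, O3 is present from the start, and no halogenation of electron-rich rings is needed. The methoxymethyl groups mark exactly O3 and O3' while O5, O7 and O4' are all benzylated, so the later sulfation would not depend on the chelation of a free 5-OH. On this point the alternative is better than the chosen plan.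
- **Against:** A6 is not commercial and needs several steps. Acyl transfer to the aryl anion competes with simple protonation to an aryl ester. The oxa-Michael acceptor is a deactivated β-aryl α-alkoxy enone next to a peri benzyloxy group. A5 is at the flavanonol oxidation level, so its two stereocentres are made only to be removed by a further dehydrogenation, and the acetal cleavage adds another step.
- **Comparison:** The two key steps carry comparable chemoselectivity risks. The alternative is the equal of the chosen plan in convergence but should be about four steps longer in the longest linear sequence.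

Alternative 3: Only C8a–O1 is cut, and ring C is closed from the 2-alkoxy-1,3-diketone A9.
- **Forward step:** With K2CO3 in DMF the enolate oxygen of A9 attacks an ortho C–F carbon of the trifluorophenyl ketone, and loss of fluoride from the Meisenheimer intermediate gives chromenone A8.
- **In favour:** This is the most dependable ring closure of the four plans. The two ortho fluorines are equivalent, the conditions are mild, and O3 and O3' are again pre-marked as acetals. On reliability of the ring-forming step and on protecting-group logic it is equal to or better than the chosen plan.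
- **Against:** Ring A arrives with fluorine at C5 and C7 where the target needs oxygen. Two further fluoride displacements by an alkoxide are required, the second on a ring already deactivated by the first alkoxy group and in competition with alkoxide attack at C2 of the pyranone. Making A9 requires C-acylation (not O-acylation) of an α-alkoxy ketone enolate.
- **Comparison:** The chosen plan starts with the ring A oxygens in place and should be three to four steps shorter. The alternative avoids bromine and strong aqueous alkali on a polyphenol.

Key step: step 4

Assumption: the target is drawn as the free bis(hydrogen sulfate); 10 and 11 would be prepared and stored as dipotassium salts, and all sulfated compounds are listed in their neutral form.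
Remark: 6 is drawn as the racemic anti adduct; 7 and 8 are drawn after loss of both acetyl groups; neither the configuration of 6 nor the timing of the saponification affects the product.

## Route

Step 1
Reactants: 1 4,6-dihydroxybenzofuran-3(2H)-one; 2 4-(benzyloxy)-3-hydroxybenzaldehyde
Product: 3 (Z)-2-[4-(benzyloxy)-3-hydroxybenzylidene]-4,6-dihydroxybenzofuran-3(2H)-one
Conditions: conc. aq. HCl, AcOH, 25 °C
Reagents that add atoms: none
Why: Acid-catalysed aldol condensation of the enolisable C2 methylene of 1 with the aldehyde, followed by dehydration; the conjugated (Z)-alkene, with the aryl group on the side of O1 and away from the C3 carbonyl, is the thermodynamic product, and aryl benzyl ethers tolerate these conditions at room temperature.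

Step 2
Reactants: 3 (Z)-2-[4-(benzyloxy)-3-hydroxybenzylidene]-4,6-dihydroxybenzofuran-3(2H)-one
Product: 4 (Z)-6-(benzyloxy)-2-[4-(benzyloxy)-3-hydroxybenzylidene]-4-hydroxybenzofuran-3(2H)-one
Conditions: BnBr (1.05 equiv), KHCO3 (1.5 equiv), DMF, 35 °C
Reagents that add atoms: benzyl bromide, BrCc1ccccc1
Why: Williamson etherification under acidity control: the 6-OH is para to the C3 carbonyl (a vinylogous acid) and is the only phenol that bicarbonate deprotonates appreciably, whereas the 4-OH is hydrogen-bonded to the carbonyl and the 3'-OH is an ordinary phenol; the same principle governs the selective 4-O-alkylation of 3,4-dihydroxybenzaldehyde.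

Step 3
Reactants: 4 (Z)-6-(benzyloxy)-2-[4-(benzyloxy)-3-hydroxybenzylidene]-4-hydroxybenzofuran-3(2H)-one
Product: 5 (Z)-4-acetoxy-2-[3-acetoxy-4-(benzyloxy)benzylidene]-6-(benzyloxy)benzofuran-3(2H)-one
Conditions: Ac2O, pyridine, DMAP (cat.), 25 °C
Reagents that add atoms: acetic anhydride, CC(=O)OC(C)=O
Why: Nucleophile-catalysed O-acylation of both remaining phenols; DMAP should overcome the hydrogen bond of the 4-OH, and the acetates mask the phenols and deactivate both rings for the bromination.

Step 4
Reactants: 5 (Z)-4-acetoxy-2-[3-acetoxy-4-(benzyloxy)benzylidene]-6-(benzyloxy)benzofuran-3(2H)-one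
Product: 9 7-(benzyloxy)-2-[4-(benzyloxy)-3-hydroxyphenyl]-3,5-dihydroxy-4H-chromen-4-one (4',7-di-O-benzylquercetin), via aurone dibromide 6 (not isolated), via ring-opened bromo diketone 7 (not isolated), via flavan-3,4-dione 8 (not isolated)
Conditions: Br2 (1.0 equiv), CH2Cl2, −20 → 0 °C, dark; evaporate; KOH (8 equiv), EtOH–H2O 3:1, argon, 0 → 25 °C; then AcOH to pH 5
Reagents that add atoms: potassium hydroxide, [K+].[OH-] (oxygen of the 3-hydroxyl); bromine, BrBr (present only in intermediates 6 and 7)
Why: This is the Auwers flavonol synthesis. Bromine adds across the exocyclic C2=CH bond of 5, the most nucleophilic π bond because both O1 and the para-benzyloxy group of ring B push into it, while ring A is held back by the C3 carbonyl and the 4-acetoxy group and ring B by the 3'-acetoxy group; this gives dibromide 6. In alkali the C2 bromide ionises with help from the O1 lone pair, hydroxide captures the oxocarbenium ion, and the hemiketal collapses by C2–O1 cleavage to the phenoxide of 1,2-diketone 7 while the acetates are saponified. The phenoxide then displaces the benzylic bromide in a 6-exo-tet closure (SN2, or SN1-like through the para-alkoxybenzyl cation), forming O1–C2 and the six-membered ring C of dione 8, which enolises to the aromatic 3-hydroxy-4-pyranone 9. Ring A of 7 is a symmetric 4-benzyloxy-2,6-dihydroxyphenyl group, so either ortho oxygen gives the same product. No stereocentre survives, since both centres of 6 become sp2 carbons in 9. The step needs addition rather than aromatic substitution, which one equivalent of bromine at low temperature in the dark without Lewis acid and the two acetates should secure; it needs substitution at C2 rather than loss of HBr, which aqueous hydroxide favours over alkoxide or amine bases; and the air-sensitive polyphenoxide is kept under argon.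

Step 5
Reactants: 9 7-(benzyloxy)-2-[4-(benzyloxy)-3-hydroxyphenyl]-3,5-dihydroxy-4H-chromen-4-one
Product: 10 7-(benzyloxy)-2-[4-(benzyloxy)-3-(sulfooxy)phenyl]-5-hydroxy-4-oxo-4H-chromen-3-yl hydrogen sulfate (dipotassium salt)
Conditions: SO3·pyridine (8 equiv), pyridine, 50 °C; then aq. KHCO3 to pH 8
Reagents that add atoms: sulfur trioxide–pyridine complex, O=S(=O)([O-])[n+]1ccccc1
Why: O-sulfation of phenols with an SO3–amine complex; the enolic 3-OH and the phenolic 3'-OH should react, while the 5-OH, locked in a six-membered hydrogen bond to the C4 carbonyl, is the least nucleophilic hydroxyl and should remain free; the basic quench keeps the monoesters as stable salts.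

Step 6
Reactants: 10 7-(benzyloxy)-2-[4-(benzyloxy)-3-(sulfooxy)phenyl]-5-hydroxy-4-oxo-4H-chromen-3-yl hydrogen sulfate (dipotassium salt)
Product: 11 5,7-dihydroxy-2-[4-hydroxy-3-(sulfooxy)phenyl]-4-oxo-4H-chromen-3-yl hydrogen sulfate (quercetin 3,3'-bissulfate, dipotassium salt)
Conditions: H2 (1 atm), 10% Pd/C, MeOH–H2O, KHCO3 buffer (pH 7–8), 25 °C
Reagents that add atoms: none
Why: Catalytic hydrogenolysis of the two aryl benzyl ethers; sulfate monoester salts and the pyranone C2=C3 bond are inert under neutral, low-pressure conditions, and the buffer prevents acid-catalysed loss of sulfate; pyridine must be removed beforehand because it slows benzyl ether hydrogenolysis.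

## Compound list

1 | 4,6-dihydroxybenzofuran-3(2H)-one | O=C1COc2cc(O)cc(O)c21 | starting material
2 | 4-(benzyloxy)-3-hydroxybenzaldehyde | O=Cc1ccc(OCc2ccccc2)c(O)c1 | starting material
3 | (Z)-2-[4-(benzyloxy)-3-hydroxybenzylidene]-4,6-dihydroxybenzofuran-3(2H)-one | O=C1/C(=C/c2ccc(OCc3ccccc3)c(O)c2)Oc2cc(O)cc(O)c21 | intermediate
4 | (Z)-6-(benzyloxy)-2-[4-(benzyloxy)-3-hydroxybenzylidene]-4-hydroxybenzofuran-3(2H)-one | O=C1/C(=C/c2ccc(OCc3ccccc3)c(O)c2)Oc2cc(OCc3ccccc3)cc(O)c21 | intermediate
5 | (Z)-4-acetoxy-2-[3-acetoxy-4-(benzyloxy)benzylidene]-6-(benzyloxy)benzofuran-3(2H)-one | O=C1/C(=C/c2ccc(OCc3ccccc3)c(OC(C)=O)c2)Oc2cc(OCc3ccccc3)cc(OC(C)=O)c21 | intermediate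
6 | rel-(2R)-4-acetoxy-2-{(S)-[3-acetoxy-4-(benzyloxy)phenyl]bromomethyl}-6-(benzyloxy)-2-bromobenzofuran-3(2H)-one (racemic anti adduct, one enantiomer drawn) | CC(=O)Oc1cc(OCc2ccccc2)cc2c1C(=O)[C@](Br)(O2)[C@@H](Br)c1ccc(OCc3ccccc3)c(OC(C)=O)c1 | intermediate
7 | 3-[4-(benzyloxy)-3-hydroxyphenyl]-1-[4-(benzyloxy)-2,6-dihydroxyphenyl]-3-bromopropane-1,2-dione (racemic, one enantiomer drawn) | O=C(c1c(O)cc(OCc2ccccc2)cc1O)C(=O)[C@@H](Br)c1ccc(OCc2ccccc2)c(O)c1 | intermediate
8 | 7-(benzyloxy)-2-[4-(benzyloxy)-3-hydroxyphenyl]-5-hydroxychromane-3,4-dione (racemic, one enantiomer drawn) | O=C1C(=O)c2c(O)cc(OCc3ccccc3)cc2O[C@@H]1c1ccc(OCc2ccccc2)c(O)c1 | intermediate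
9 | 7-(benzyloxy)-2-[4-(benzyloxy)-3-hydroxyphenyl]-3,5-dihydroxy-4H-chromen-4-one (4',7-di-O-benzylquercetin) | O=c1c(O)c(-c2ccc(OCc3ccccc3)c(O)c2)oc2cc(OCc3ccccc3)cc(O)c12 | intermediate
10 | 7-(benzyloxy)-2-[4-(benzyloxy)-3-(sulfooxy)phenyl]-5-hydroxy-4-oxo-4H-chromen-3-yl hydrogen sulfate | O=c1c(OS(=O)(=O)O)c(-c2ccc(OCc3ccccc3)c(OS(=O)(=O)O)c2)oc2cc(OCc3ccccc3)cc(O)c12 | intermediate
11 | 5,7-dihydroxy-2-[4-hydroxy-3-(sulfooxy)phenyl]-4-oxo-4H-chromen-3-yl hydrogen sulfate (quercetin 3,3'-bissulfate) | O=c1c(OS(=O)(=O)O)c(-c2ccc(O)c(OS(=O)(=O)O)c2)oc2cc(O)cc(O)c12 | target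

## Step count and least certain steps

Total step count: 6. Longest linear sequence: 6 steps (from 1 and 2 to 11).

Step 4 (key step). The most likely failure is electrophilic substitution by bromine at C5 or C7 of ring A, which now carries an activating benzyloxy group, in competition with addition to the alkene. In the alkaline stage, loss of HBr or ethanolysis at the doubly activated benzylic position could outrun the ring closure. Fallback: set out from 3 and acetylate all three phenols (Ac2O, pyridine) to (Z)-4,6-diacetoxy-2-[3-acetoxy-4-(benzyloxy)benzylidene]benzofuran-3(2H)-one F1, in which ring A is doubly deactivated. Add bromine to give its dibromide F2 and treat this with aqueous ethanolic KOH to obtain 4'-O-benzylquercetin F3. Benzylate F3 at the 7-hydroxyl, its most acidic phenol (BnBr, 1.0 equiv, KHCO3, DMF), to rejoin the route at 9. The price is that this last alkylation has to be won against the enolic 3-OH.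

Step 2. The most likely failure is a second alkylation at O3' or O4, or incomplete conversion because triphenol 3 is poorly soluble. Fallback: set out from 1 and benzylate it before the condensation (BnBr, KHCO3, DMF) to 6-(benzyloxy)-4-hydroxybenzofuran-3(2H)-one F4, which has only one competing, chelated phenol. Condense F4 with 2 under the conditions of step 1 to rejoin the route at 4.

Step 5. The most likely failure is incomplete sulfation of the hydrogen-bonded enolic 3-OH, giving mono-sulfate mixtures, or the onset of sulfation at O5 when the reaction is forced; the polar salts would be hard to separate. Fallback: set out from 9 and use a protected sulfate transfer (2,2,2-trichloroethyl chlorosulfate, Et3N, DMAP, THF) to give the neutral, chromatographable bis(2,2,2-trichloroethyl sulfate) diester F5. Reductive removal of the trichloroethyl groups with Zn and HCO2NH4 in MeOH leaves the benzyl ethers intact and rejoins the route at 10.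

Step 6. The most likely failure is loss of a sulfate group, the enol sulfate first, by acid-catalysed hydrolysis if the medium drifts acidic, or stalling of the hydrogenolysis by residual pyridine. Fallback: set out from 9 and install acid-stable alkyl-protected sulfates with isobutyl chlorosulfate and NaN(SiMe3)2 (2 equiv) in THF to give 4',7-di-O-benzylquercetin 3,3'-bis(isobutyl sulfate) F6. Hydrogenolyse the benzyl ethers of this neutral diester (H2, Pd/C) to quercetin 3,3'-bis(isobutyl sulfate) F7, then remove the isobutyl groups with NaI in acetone at 55 °C to rejoin the route at 11.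

## Further compounds

F1 | step 4 | (Z)-4,6-diacetoxy-2-[3-acetoxy-4-(benzyloxy)benzylidene]benzofuran-3(2H)-one | O=C1/C(=C/c2ccc(OCc3ccccc3)c(OC(C)=O)c2)Oc2cc(OC(C)=O)cc(OC(C)=O)c21
F2 | step 4 | rel-(2R)-4,6-diacetoxy-2-{(S)-[3-acetoxy-4-(benzyloxy)phenyl]bromomethyl}-2-bromobenzofuran-3(2H)-one (racemic anti adduct, one enantiomer drawn) | CC(=O)Oc1cc(OC(C)=O)cc2c1C(=O)[C@](Br)(O2)[C@@H](Br)c1ccc(OCc3ccccc3)c(OC(C)=O)c1
F3 | step 4 | 2-[4-(benzyloxy)-3-hydroxyphenyl]-3,5,7-trihydroxy-4H-chromen-4-one (4'-O-benzylquercetin) | O=c1c(O)c(-c2ccc(OCc3ccccc3)c(O)c2)oc2cc(O)cc(O)c12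
F4 | step 2 | 6-(benzyloxy)-4-hydroxybenzofuran-3(2H)-one | O=C1COc2cc(OCc3ccccc3)cc(O)c21
F5 | step 5 | 4',7-di-O-benzylquercetin 3,3'-bis(2,2,2-trichloroethyl sulfate) | O=c1c(OS(=O)(=O)OCC(Cl)(Cl)Cl)c(-c2ccc(OCc3ccccc3)c(OS(=O)(=O)OCC(Cl)(Cl)Cl)c2)oc2cc(OCc3ccccc3)cc(O)c12
F6 | step 6 | 4',7-di-O-benzylquercetin 3,3'-bis(isobutyl sulfate) | O=c1c(OS(=O)(=O)OCC(C)C)c(-c2ccc(OCc3ccccc3)c(OS(=O)(=O)OCC(C)C)c2)oc2cc(OCc3ccccc3)cc(O)c12
F7 | step 6 | quercetin 3,3'-bis(isobutyl sulfate) | O=c1c(OS(=O)(=O)OCC(C)C)c(-c2ccc(O)c(OS(=O)(=O)OCC(C)C)c2)oc2cc(O)cc(O)c12
A1 | alternative 1 | 5-(benzyloxy)-2-{1-(tert-butyldimethylsilyloxy)-3-[4-(benzyloxy)-3-(methoxymethoxy)phenyl]prop-2-yn-1-yl}-3-(triisopropylsilyloxy)phenol (racemic, one enantiomer drawn) | Oc1cc(OCc2ccccc2)cc(O[Si](C(C)C)(C(C)C)C(C)C)c1[C@@H](O[Si](C)(C)C(C)(C)C)C#Cc1ccc(OCc2ccccc2)c(OCOC)c1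
A2 | alternative 1 | 3-(benzyloxy)cyclobut-2-en-1-one | O=C1CC(OCc2ccccc2)=C1
A3 | alternative 1 | tert-butyl({5-[4-(benzyloxy)-3-(methoxymethoxy)phenyl]-1-(triisopropylsilyloxy)penta-1,4-diyn-3-yl}oxy)dimethylsilane (racemic, one enantiomer drawn) | CC(C)[Si](OC#C[C@@H](O[Si](C)(C)C(C)(C)C)C#Cc1ccc(OCc2ccccc2)c(OCOC)c1)(C(C)C)C(C)C
A4 | alternative 1 | 7-(benzyloxy)-2-[4-(benzyloxy)-3-(methoxymethoxy)phenyl]-5-(triisopropylsilyloxy)-4H-chromen-4-one | O=c1cc(-c2ccc(OCc3ccccc3)c(OCOC)c2)oc2cc(OCc3ccccc3)cc(O[Si](C(C)C)(C(C)C)C(C)C)c12
A5 | alternative 2 | trans-5,7-bis(benzyloxy)-2-[4-(benzyloxy)-3-(methoxymethoxy)phenyl]-3-(methoxymethoxy)chroman-4-one (racemic, one enantiomer drawn) | COCOc1cc(ccc1OCc1ccccc1)[C@@H]1[C@H](C(=O)c2c(OCc3ccccc3)cc(OCc3ccccc3)cc2O1)OCOC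
A6 | alternative 2 | 3,5-bis(benzyloxy)-2-(trimethylsilyl)phenyl trifluoromethanesulfonate | C[Si](C)(C)c1c(OCc2ccccc2)cc(OCc2ccccc2)cc1OS(=O)(=O)C(F)(F)F
A7 | alternative 2 | (Z)-3-[4-(benzyloxy)-3-(methoxymethoxy)phenyl]-2-(methoxymethoxy)acrylic acid | COCO/C(=C\c1ccc(OCc2ccccc2)c(OCOC)c1)C(=O)O
A8 | alternative 3 | 2-[4-(benzyloxy)-3-(methoxymethoxy)phenyl]-5,7-difluoro-3-(methoxymethoxy)-4H-chromen-4-one | O=c1c(OCOC)c(-c2ccc(OCc3ccccc3)c(OCOC)c2)oc2cc(F)cc(F)c12
A9 | alternative 3 | 1-[4-(benzyloxy)-3-(methoxymethoxy)phenyl]-2-(methoxymethoxy)-3-(2,4,6-trifluorophenyl)propane-1,3-dione | COCOC(C(=O)c1c(F)cc(F)cc1F)C(=O)c1ccc(OCc2ccccc2)c(OCOC)c1
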